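**Plan**

- Labels: ring A is the guaiacyl ring on C7; C7–C8–C9 is the glycerol chain; ring B is the 2,6-dimethoxyaryl ring on the C8 oxygen; ring C is the dihydrofuran (O1, C2, C3) fused to benzene ring D.
- Retrosynthetic cuts, in order: silyl groups and the two primary alcohols (back to esters); C2–C3 of ring C (carbene C–H insertion); the aryl–C(N2) bond on ring D; the ring D O–CH2 ether; last, O–C8 and C7–C8 together.
- Enabling feature: C8 alone is bonded to the ring B oxygen, to carbinol carbon C7 and to C9, so it can be the carbene carbon of a diazoacetate (C9 as ester carbon) captured by the ring B phenol O–H and then by the ring A aldehyde.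
- Forward: ring A, chain and ring B are joined first in one three-component step; the ring B bromide becomes CH2OH and is etherified with the ring D iodophenol; the diazoacetate is placed on ring D; ring C closes last and is the only ring formed.
- Stereochemistry: C7/C8 (7R,8S, erythro) from the chiral zirconium BINOLate in the aldol capture; C2/C3 (cis, 2R,3R) from Rh2(S-PTTL)4 in the C–H insertion; later steps leave all four centres untouched.

Key step: step 1

Abbreviations: TBS = tert-butyldimethylsilyl; R* = (1R,2S)-1,3-bis(TBS-oxy)-1-[4-(TBS-oxy)-3-methoxyphenyl]propan-2-yl (the silylated ring A–C7–C8–C9 unit, bonded through C8); Rh2(S-PTTL)4 = dirhodium tetrakis[N-phthaloyl-(S)-tert-leucinate].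

Assumption: Rh2(S-PTTL)4 is taken to give the cis-2R,3S ester as expected from simpler 2-benzyloxyaryl diazoacetates; if this sense proves opposite, the mirror-image ligand is used. The enantiomer of the BINOL zirconium catalyst is chosen so that the 2R,3R adduct is formed.

**Route**

Step 1
Reactants: 1 4-bromo-2,6-dimethoxyphenol; 2 ethyl diazoacetate; 3 4-(tert-butyldimethylsilyloxy)-3-methoxybenzaldehyde
Product: 5 ethyl (2R,3R)-2-(4-bromo-2,6-dimethoxyphenoxy)-3-[4-(TBS-oxy)-3-methoxyphenyl]-3-hydroxypropanoate (anti aldol = erythro), via protic oxonium ylide 4 (not isolated)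
Conditions: Rh2(OAc)4 (2 mol %), Zr(OtBu)4 (20 mol %), BINOL (40 mol %, enantiomer giving 2R,3R), 4 Å MS, CH2Cl2, −20 °C; 2 (1.5 equiv) added over 6 h to 1 (1.0 equiv) and 3 (1.5 equiv)
Reagents that add atoms: none
Why: Proposed new method: Rh2(OAc)4 converts 2 into an electrophilic rhodium carbene that the phenol oxygen of 1 attacks (O–C8 bond) to give the protic oxonium ylide 4, in equilibrium with its enol; before the usual 1,2-proton shift completes an O–H insertion, this nucleophile adds to aldehyde 3 held on the zirconium BINOLate (C7–C8 bond). The closest known reaction type is the dirhodium/chiral acid co-catalysed three-component coupling of aryldiazoacetates with alcohols and aldehydes by oxonium-ylide trapping; a diazoacetate with hydrogen on the carbene carbon and a phenol as O–H partner have not been shown, because the proton shift is faster for such ylides. No ring is closed in this step. C7 and C8 arise together in the aldol event: zirconium binds the aldehyde and the enol oxygen in a closed six-membered transition state that should lead to the anti aldol (erythro in lignan terms), and the BINOL ligand chooses the aldehyde face, so both centres are under catalyst control. The selectivity needed is aldol capture over proton shift and over carbene dimerisation; slow addition of 2, an excess of the activated aldehyde and low temperature serve this, the two ortho methoxy groups of 1 may hydrogen-bond the O–H of the ylide and so slow its transfer to carbon, and the silyl (not alkyl) ether on ring A keeps the aldehyde a better acceptor.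

Step 2
Reactants: 5 ethyl (2R,3R)-2-(4-bromo-2,6-dimethoxyphenoxy)-3-[4-(TBS-oxy)-3-methoxyphenyl]-3-hydroxypropanoate
Product: 6 (1R,2S)-2-(4-bromo-2,6-dimethoxyphenoxy)-1-[4-(TBS-oxy)-3-methoxyphenyl]propane-1,3-diol
Conditions: LiBH4, THF, MeOH (1 equiv), 0 °C → rt
Reagents that add atoms: none
Why: Ester reduction with LiBH4 turns the α-aryloxy ester into the C9 primary alcohol without touching the aryl bromide, the aryl silyl ether or the two stereocentres (the C8 descriptor changes from R to S by priority only).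

Step 3
Reactants: 6 (1R,2S)-2-(4-bromo-2,6-dimethoxyphenoxy)-1-[4-(TBS-oxy)-3-methoxyphenyl]propane-1,3-diol
Product: 7 (1R,2S)-2-(4-bromo-2,6-dimethoxyphenoxy)-1,3-bis(TBS-oxy)-1-[4-(TBS-oxy)-3-methoxyphenyl]propane (R*–O–aryl bromide)
Conditions: TBSOTf, 2,6-lutidine, CH2Cl2, −78 → 0 °C
Reagents that add atoms: tert-butyldimethylsilyl trifluoromethanesulfonate, CC(C)(C)[Si](C)(C)OS(=O)(=O)C(F)(F)F
Why: Silyl ether formation with the silyl triflate covers the primary C9 and the hindered benzylic C7 hydroxyl, as required for the organolithium, Mitsunobu and carbene steps that follow.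

Step 4
Reactants: 7 R*–O–(4-bromo-2,6-dimethoxyphenyl)
Product: 10 (4-{[R*]oxy}-3,5-dimethoxyphenyl)methanol, via aryllithium 8 (not isolated), via ring B aldehyde 9 (not isolated)
Conditions: n-BuLi, THF, −78 °C; DMF, −78 → 0 °C; then MeOH, NaBH4, 0 °C; aq. NH4Cl
Reagents that add atoms: N,N-dimethylformamide, CN(C)C=O
Why: Bromine–lithium exchange, formylation of the aryllithium with DMF and borohydride reduction of the aldehyde released on adding methanol give the benzylic alcohol in one flask, the silyl ethers being stable to n-BuLi at −78 °C.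

Step 5
Reactants: 11 methyl 3-(4-hydroxy-3-methoxyphenyl)propanoate
Product: 12 methyl 3-(4-hydroxy-3-iodo-5-methoxyphenyl)propanoate
Conditions: I2, NaHCO3, THF/H2O, 0 °C → rt
Reagents that add atoms: iodine, II
Why: Electrophilic aromatic iodination of the phenol under mild base goes to the only free position ortho to the hydroxyl, the para position being occupied by the side chain.

Step 6
Reactants: 10 (4-{[R*]oxy}-3,5-dimethoxyphenyl)methanol; 12 methyl 3-(4-hydroxy-3-iodo-5-methoxyphenyl)propanoate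
Product: 13 methyl 3-{4-[(4-{[R*]oxy}-3,5-dimethoxybenzyl)oxy]-3-iodo-5-methoxyphenyl}propanoate
Conditions: PPh3, DIAD, THF, 0 °C → rt
Reagents that add atoms: none
Why: Mitsunobu etherification joins the primary benzylic alcohol to the acidic ortho-iodophenol under neutral conditions that spare silyl ethers and the ester, and no stereocentre is involved.

Step 7
Reactants: 13 methyl 3-{4-[(4-{[R*]oxy}-3,5-dimethoxybenzyl)oxy]-3-iodo-5-methoxyphenyl}propanoate; 2 ethyl diazoacetate
Product: 14 ethyl 2-diazo-2-{2-[(4-{[R*]oxy}-3,5-dimethoxybenzyl)oxy]-3-methoxy-5-(3-methoxy-3-oxopropyl)phenyl}acetate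
Conditions: Pd(PPh3)4 (5 mol %), Ag2CO3 (0.5 equiv), Et3N, toluene, rt
Reagents that add atoms: none
Why: Palladium-catalysed C–H arylation of a diazoacetate with an aryl iodide (oxidative addition to zerovalent palladium, silver-assisted transfer of the deprotonated diazo ester, reductive elimination) installs the aryl diazoacetate at room temperature with the diazo group retained.

Step 8
Reactants: 14 ethyl 2-diazo-2-{2-[(4-{[R*]oxy}-3,5-dimethoxybenzyl)oxy]-3-methoxy-5-(3-methoxy-3-oxopropyl)phenyl}acetate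
Product: 15 ethyl (2R,3S)-2-(4-{[R*]oxy}-3,5-dimethoxyphenyl)-7-methoxy-5-(3-methoxy-3-oxopropyl)-2,3-dihydro-1-benzofuran-3-carboxylate (2,3-cis)
Conditions: Rh2(S-PTTL)4 (2 mol %), toluene, −60 °C
Reagents that add atoms: none
Why: Intramolecular 1,5 C–H insertion of the rhodium carbene into the benzylic O–CH2 bond closes ring C through C2–C3, the insertion giving the cis ester as kinetic product and the chiral carboxylate ligands choosing the carbene face so that C2 (R) and C3 (S) are set under catalyst control, with the remote C7/C8 centres expected to have little influence.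

Step 9
Reactants: 15 ethyl (2R,3S)-2-(4-{[R*]oxy}-3,5-dimethoxyphenyl)-7-methoxy-5-(3-methoxy-3-oxopropyl)-2,3-dihydro-1-benzofuran-3-carboxylate
Product: 16 3-[(2R,3R)-2-(4-{[R*]oxy}-3,5-dimethoxyphenyl)-3-(hydroxymethyl)-7-methoxy-2,3-dihydro-1-benzofuran-5-yl]propan-1-ol (2,3-cis)
Conditions: i-Bu2AlH (excess), CH2Cl2, −78 → 0 °C; aq. potassium sodium tartrate
Reagents that add atoms: none
Why: Ester reduction with the non-basic hydride i-Bu2AlH converts both the C3 ester and the side-chain ester to primary alcohols without enolising C3, so the cis relation is kept (the C3 descriptor changes from S to R by priority only).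

Step 10
Reactants: 16 3-[(2R,3R)-2-(4-{[R*]oxy}-3,5-dimethoxyphenyl)-3-(hydroxymethyl)-7-methoxy-2,3-dihydro-1-benzofuran-5-yl]propan-1-ol
Product: 17 (1R,2S)-2-{4-[(2R,3R)-3-(hydroxymethyl)-5-(3-hydroxypropyl)-7-methoxy-2,3-dihydro-1-benzofuran-2-yl]-2,6-dimethoxyphenoxy}-1-(4-hydroxy-3-methoxyphenyl)propane-1,3-diol
Conditions: Bu4NF, AcOH, THF, 0 °C → rt
Reagents that add atoms: none
Why: Fluoride-mediated desilylation removes the two alkyl silyl ethers and the aryl silyl ether in one operation, acetic acid buffering protecting the free p-hydroxybenzyl alcohol and the cis-dihydrobenzofuran from base.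

**Compound list**

1 | 4-bromo-2,6-dimethoxyphenol | COc1cc(Br)cc(OC)c1O | starting material
2 | ethyl diazoacetate | CCOC(=O)C=[N+]=[N-] | starting material
3 | 4-(tert-butyldimethylsilyloxy)-3-methoxybenzaldehyde | COc1cc(C=O)ccc1O[Si](C)(C)C(C)(C)C | starting material
4 | protic oxonium ylide from 1 and the carbene of 2 | CCOC(=O)[CH-][OH+]c1c(OC)cc(Br)cc1OC | intermediate
5 | ethyl (2R,3R)-2-(4-bromo-2,6-dimethoxyphenoxy)-3-[4-(TBS-oxy)-3-methoxyphenyl]-3-hydroxypropanoate | COc1cc([C@@H](O)[C@H](C(=O)OCC)Oc2c(OC)cc(Br)cc2OC)ccc1O[Si](C)(C)C(C)(C)C | intermediate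
6 | (1R,2S)-2-(4-bromo-2,6-dimethoxyphenoxy)-1-[4-(TBS-oxy)-3-methoxyphenyl]propane-1,3-diol | COc1cc([C@@H](O)[C@H](CO)Oc2c(OC)cc(Br)cc2OC)ccc1O[Si](C)(C)C(C)(C)C | intermediate
7 | (1R,2S)-2-(4-bromo-2,6-dimethoxyphenoxy)-1,3-bis(TBS-oxy)-1-[4-(TBS-oxy)-3-methoxyphenyl]propane | COc1cc([C@@H](O[Si](C)(C)C(C)(C)C)[C@H](CO[Si](C)(C)C(C)(C)C)Oc2c(OC)cc(Br)cc2OC)ccc1O[Si](C)(C)C(C)(C)C | intermediate
8 | aryllithium from 7 (Li in place of Br) | COc1cc([C@@H](O[Si](C)(C)C(C)(C)C)[C@H](CO[Si](C)(C)C(C)(C)C)Oc2c(OC)cc([Li])cc2OC)ccc1O[Si](C)(C)C(C)(C)C | intermediate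
9 | 4-{[R*]oxy}-3,5-dimethoxybenzaldehyde | COc1cc([C@@H](O[Si](C)(C)C(C)(C)C)[C@H](CO[Si](C)(C)C(C)(C)C)Oc2c(OC)cc(C=O)cc2OC)ccc1O[Si](C)(C)C(C)(C)C | intermediate
10 | (4-{[R*]oxy}-3,5-dimethoxyphenyl)methanol | COc1cc([C@@H](O[Si](C)(C)C(C)(C)C)[C@H](CO[Si](C)(C)C(C)(C)C)Oc2c(OC)cc(CO)cc2OC)ccc1O[Si](C)(C)C(C)(C)C | intermediate
11 | methyl 3-(4-hydroxy-3-methoxyphenyl)propanoate | COC(=O)CCc1ccc(O)c(OC)c1 | starting material
12 | methyl 3-(4-hydroxy-3-iodo-5-methoxyphenyl)propanoate | COC(=O)CCc1cc(I)c(O)c(OC)c1 | intermediate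
13 | methyl 3-{4-[(4-{[R*]oxy}-3,5-dimethoxybenzyl)oxy]-3-iodo-5-methoxyphenyl}propanoate | COc1cc([C@@H](O[Si](C)(C)C(C)(C)C)[C@H](CO[Si](C)(C)C(C)(C)C)Oc2c(OC)cc(COc3c(I)cc(CCC(=O)OC)cc3OC)cc2OC)ccc1O[Si](C)(C)C(C)(C)C | intermediate
14 | ethyl 2-diazo-2-{2-[(4-{[R*]oxy}-3,5-dimethoxybenzyl)oxy]-3-methoxy-5-(3-methoxy-3-oxopropyl)phenyl}acetate | COc1cc([C@@H](O[Si](C)(C)C(C)(C)C)[C@H](CO[Si](C)(C)C(C)(C)C)Oc2c(OC)cc(COc3c(C(=[N+]=[N-])C(=O)OCC)cc(CCC(=O)OC)cc3OC)cc2OC)ccc1O[Si](C)(C)C(C)(C)C | intermediate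
15 | ethyl (2R,3S)-2-(4-{[R*]oxy}-3,5-dimethoxyphenyl)-7-methoxy-5-(3-methoxy-3-oxopropyl)-2,3-dihydro-1-benzofuran-3-carboxylate (cis) | COc1cc([C@@H](O[Si](C)(C)C(C)(C)C)[C@H](CO[Si](C)(C)C(C)(C)C)Oc2c(OC)cc([C@@H]3Oc4c(OC)cc(CCC(=O)OC)cc4[C@@H]3C(=O)OCC)cc2OC)ccc1O[Si](C)(C)C(C)(C)C | intermediate
16 | 3-[(2R,3R)-2-(4-{[R*]oxy}-3,5-dimethoxyphenyl)-3-(hydroxymethyl)-7-methoxy-2,3-dihydro-1-benzofuran-5-yl]propan-1-ol (cis) | COc1cc([C@@H](O[Si](C)(C)C(C)(C)C)[C@H](CO[Si](C)(C)C(C)(C)C)Oc2c(OC)cc([C@@H]3Oc4c(OC)cc(CCCO)cc4[C@@H]3CO)cc2OC)ccc1O[Si](C)(C)C(C)(C)C | intermediate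
17 | (1R,2S)-2-{4-[(2R,3R)-3-(hydroxymethyl)-5-(3-hydroxypropyl)-7-methoxy-2,3-dihydro-1-benzofuran-2-yl]-2,6-dimethoxyphenoxy}-1-(4-hydroxy-3-methoxyphenyl)propane-1,3-diol | COc1cc([C@@H](O)[C@H](CO)Oc2c(OC)cc([C@@H]3Oc4c(OC)cc(CCCO)cc4[C@@H]3CO)cc2OC)ccc1O | target

**Step count and risks**

Total step count: 10. Longest linear sequence: 9 steps (steps 1–4 and 6–10); step 5 is a one-step side branch.

Steps most likely to fail:

1. Step 1. The 1,2-proton shift of the ylide may outrun aldol capture, so that only O–H insertion takes place, or capture may occur with poor anti and facial selectivity. The fallback uses known chemistry, sets out from phenol 1 and rejoins at 7, bypassing steps 2 and 3.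
 - O-Alkylation of 1 with chloroacetic acid (NaOH, H2O, reflux) gives (4-bromo-2,6-dimethoxyphenoxy)acetic acid F1.
 - N-Acylation of (R)-4-benzyl-2-oxazolidinone (DCC, DMAP, CH2Cl2) gives the imide F2.
 - Evans aldol with aldehyde 3 (Bu2BOTf, i-Pr2NEt, CH2Cl2, −78 → 0 °C) gives the syn adduct F3, in which C8 is already correct and C7 is epimeric.
 - LiBH4 removes the auxiliary to give the threo diol F4.
 - TBSCl and imidazole silylate the primary hydroxyl only, giving the C9 silyl ether F5.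
 - Mitsunobu inversion at C7 with 4-nitrobenzoic acid (PPh3, DIAD) gives the ester F6.
 - Brief methanolysis (K2CO3, MeOH, 0 °C) gives the erythro alcohol F7.
 - TBSOTf and 2,6-lutidine then silylate C7–OH, and the phenol again should the carbonate have freed it, which is compound 7.

2. Step 8. Facial selection by the catalyst may be poor on this large substrate, so that both cis diastereomers form, or the carbene may be diverted by ether oxygens or traces of water. The fallback closes ring C at the aromatic oxidation level and sets both centres by hydrogenation; it sets out from diazo ester 14 and comes back at 15.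
 - Insertion with achiral Rh2(OAc)4 still closes the ring and should give 15 together with its cis-(2S,3R) diastereomer F8.
 - DDQ dehydrogenation (dioxane, 80 °C) converges the mixture on the benzofuran ester F9.
 - cis-Hydrogenation of the furan C2=C3 bond with a chiral ruthenium N-heterocyclic carbene catalyst (Ru(cod)(2-methylallyl)2, chiral imidazolinium salt, KOtBu, H2) should set C2 and C3 in one syn addition and return 15. The reach of this catalyst class to a 2-aryl-3-ester benzofuran is not established.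

3. Step 7. Oxidative addition and transfer of the diazo ester may be slow at the ortho-alkoxy iodide, so that metal-induced decomposition of ethyl diazoacetate dominates. The fallback sets out from iodide 13 and comes back at 14.
 - Negishi-type coupling with the Reformatsky reagent BrZnCH2CO2Et (Pd(dba)2, P(t-Bu)3, THF, rt) gives the ethyl arylacetate F10.
 - Regitz diazo transfer (4-acetamidobenzenesulfonyl azide, DBU, MeCN, 0 °C) then gives 14.

**Further compounds**

F1 | step 1 | (4-bromo-2,6-dimethoxyphenoxy)acetic acid | COc1cc(Br)cc(OC)c1OCC(=O)O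
F2 | step 1 | (R)-4-benzyl-3-[(4-bromo-2,6-dimethoxyphenoxy)acetyl]oxazolidin-2-one | COc1cc(Br)cc(OC)c1OCC(=O)N2[C@H](Cc3ccccc3)COC2=O
F3 | step 1 | (R)-4-benzyl-3-{(2R,3S)-2-(4-bromo-2,6-dimethoxyphenoxy)-3-hydroxy-3-[4-(TBS-oxy)-3-methoxyphenyl]propanoyl}oxazolidin-2-one (syn aldol) | COc1cc([C@H](O)[C@H](C(=O)N3[C@H](Cc4ccccc4)COC3=O)Oc2c(OC)cc(Br)cc2OC)ccc1O[Si](C)(C)C(C)(C)C
F4 | step 1 | (1S,2S)-2-(4-bromo-2,6-dimethoxyphenoxy)-1-[4-(TBS-oxy)-3-methoxyphenyl]propane-1,3-diol (threo) | COc1cc([C@H](O)[C@H](CO)Oc2c(OC)cc(Br)cc2OC)ccc1O[Si](C)(C)C(C)(C)C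
F5 | step 1 | (1S,2S)-2-(4-bromo-2,6-dimethoxyphenoxy)-3-(TBS-oxy)-1-[4-(TBS-oxy)-3-methoxyphenyl]propan-1-ol | COc1cc([C@H](O)[C@H](CO[Si](C)(C)C(C)(C)C)Oc2c(OC)cc(Br)cc2OC)ccc1O[Si](C)(C)C(C)(C)C
F6 | step 1 | (1R,2S)-2-(4-bromo-2,6-dimethoxyphenoxy)-3-(TBS-oxy)-1-[4-(TBS-oxy)-3-methoxyphenyl]propyl 4-nitrobenzoate | COc1cc([C@@H](OC(=O)c3ccc(cc3)[N+](=O)[O-])[C@H](CO[Si](C)(C)C(C)(C)C)Oc2c(OC)cc(Br)cc2OC)ccc1O[Si](C)(C)C(C)(C)C
F7 | step 1 | (1R,2S)-2-(4-bromo-2,6-dimethoxyphenoxy)-3-(TBS-oxy)-1-[4-(TBS-oxy)-3-methoxyphenyl]propan-1-ol (erythro) | COc1cc([C@@H](O)[C@H](CO[Si](C)(C)C(C)(C)C)Oc2c(OC)cc(Br)cc2OC)ccc1O[Si](C)(C)C(C)(C)C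
F8 | step 8 | cis-(2S,3R) diastereomer of 15 | COc1cc([C@@H](O[Si](C)(C)C(C)(C)C)[C@H](CO[Si](C)(C)C(C)(C)C)Oc2c(OC)cc([C@H]3Oc4c(OC)cc(CCC(=O)OC)cc4[C@H]3C(=O)OCC)cc2OC)ccc1O[Si](C)(C)C(C)(C)C
F9 | step 8 | ethyl 2-(4-{[R*]oxy}-3,5-dimethoxyphenyl)-7-methoxy-5-(3-methoxy-3-oxopropyl)-1-benzofuran-3-carboxylate | COc1cc([C@@H](O[Si](C)(C)C(C)(C)C)[C@H](CO[Si](C)(C)C(C)(C)C)Oc2c(OC)cc(-c3oc4c(OC)cc(CCC(=O)OC)cc4c3C(=O)OCC)cc2OC)ccc1O[Si](C)(C)C(C)(C)C
F10 | step 7 | ethyl 2-{2-[(4-{[R*]oxy}-3,5-dimethoxybenzyl)oxy]-3-methoxy-5-(3-methoxy-3-oxopropyl)phenyl}acetate | COc1cc([C@@H](O[Si](C)(C)C(C)(C)C)[C@H](CO[Si](C)(C)C(C)(C)C)Oc2c(OC)cc(COc3c(CC(=O)OCC)cc(CCC(=O)OC)cc3OC)cc2OC)ccc1O[Si](C)(C)C(C)(C)C
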